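(The data were computed on assumed constants; the scatter is artificial.)

- The winter run is the one earlier flask that moves: between 15.0 min and 50.0 min its target climbs from 14.4% to 55.6%, a pace that would take 85.0 min for the whole charge at c(substrate) = 44 mM.
- Substrate and reagent have to meet, so this reckoning assumes that, at fixed equivalents, the pace in percent grows in step with c(substrate).
- At 35 °C this gives 170 min for the sweep time, the time target would need at 22 mM to gain the whole charge at a steady pace.
- The midnight run ends at 0%, and its highest reading, 1.3%, is gone again at 3.00 h. Granting it a true rise of that size over 6.00 h puts the sweep time at −6 °C and 22 mM at 231 h or longer.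
- Between these two temperatures the sweep time therefore grows by a factor of at least 81.5, an apparent activation energy of at least 73.5 kJ/mol. This floor carries the ladder below, fastest rung first.

| flask | substrate | reagent | temperature | remark | time |
|---|---|---|---|---|---|
| midnight | 11 mM | 1.1 equiv | −6 °C | run made earlier |  |
| winter | 44 mM | 1.1 equiv | 35 °C | run made earlier |  |
| dusk | 22 mM | 0.55 equiv | −6 °C | run made earlier |  |
| red | 22 mM | 1.10 equiv | 25 °C |  | 1.5 h |
| green | 22 mM | 1.10 equiv | −25 °C |  | 1.5 h |
| amber | 22 mM | 1.10 equiv | 0 °C |  | 1.5 h |
| blue | 22 mM | 1.10 equiv | 50 °C |  | 1.5 h |

midnight run (percent of the substrate charged): time / h: target / % = 1.00: 0; 2.00: 1.3; 3.00: 0; 4.00: 0.1; 5.00: 0.8; 6.00: 0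

winter run (percent of the substrate charged): time / min: target / % = 8.00: 6.2; 15.0: 14.4; 25.0: 28.5; 30.0: 33.7; 40.0: 46.3; 50.0: 55.6

dusk run (percent of the substrate charged): time / h: target / % = 0.500: 0.1; 0.833: 0; 1.50: 0.5; 3.00: 0; 6.00: 0

(readings scatter by 0.5 percentage points)

- a reading or a percentage of target counts all its forms, free or not

1. which flask leads in amount of target, in percent of the substrate charged ("all alike" within 1.5 percentage points) (red / green / amber / blue / all alike)
2. how much target is there at the end, in percent of the substrate charged: red
3. how much target is there at the end, in percent of the substrate charged: green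
4. how much target is there at the end, in percent of the substrate charged: amber
5. how much target is there at the end, in percent of the substrate charged: blue

- Blue, at 50 °C: the sweep time is at most 44.9 min, shorter than 1.5 h, so blue should end close to full conversion.
- Red, at 25 °C: the same line gives a sweep time of 7.41 h, so about 20.2% of the charge as target. This figure is rough, and red should stand partway.
- Amber, at 0 °C: the sweep time is at least 112 h, longer than 1.5 h, so amber should stay at or below about 1.34%.
- Green, at −25 °C: the sweep time is at least 2900 h, far longer than 1.5 h, so green should show no readable target.
- The forecast, made apart from this reckoning, names blue as leader with 88%, then red 17%, amber 0.4% and green 0%, saying of the cold flasks that “there is essentially nothing”.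
- The flasks give: blue leads with 96.0%, then red 25.6%, amber 0.162% and green 0%.

    substrate + reagent → intermediate (k = 0.0122 /M/s, Ea = 69.0 kJ/mol)
    intermediate → target (k = 1.56 × 10⁻⁴ /s, Ea = 92.0 kJ/mol)
    crystals ⇌ target, rate k3*(cs3 - [target]) while solid is left; crystals form when [target] > cs3 (solubility = 20.0 mM, k = 0.00308 /s)
    (constants at 25 °C)

- Green ends at 0%; its sweep time, reckoned from 170 min, is at least 2900 h. The neighbouring flask is green run at −50 °C, all else held. The same reckoning from 170 min gives a sweep time of at least 1.57 × 10⁵ h, against 2900 h for green and the same 1.5 h. That flask ends with 0% target, and >99.9% of its substrate is still there.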